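Remark on conventions: bicyclic compounds are described with eudesmane numbering (C10 = quaternary carbon carrying methyl C14; C5 = ring-fusion CH; C4 carries C15; C6 carries the oxygen; C7 carries the isopropyl group; ring A = C1–C5 and C10, ring B = C5–C10). β is the face of the C10 methyl group.

## Analysis of the target

The target 19 is a trans-fused eudesmane (two six-membered carbocycles sharing the C5–C10 bond) with the configuration (3R,4R,5S,6R,7S,10S). It carries a 3α-hydroxyl, a 4β-hydroxyl with the 4α-methyl C15, a 6β-benzoate, a 7β-isopropyl group and the angular 10β-methyl. All six stereocentres are contiguous: C3 to C7 form an unbroken chain, and the quaternary C10 is bonded to C5 and trans to its hydrogen. The two hydroxyls are trans-diaxial; the 4β-hydroxyl, the 6β-ester oxygen and the C10 methyl are mutually 1,3-diaxial on the β face, while the isopropyl group is equatorial. The benzoate is labile to base and hydride, can migrate to the syn-axial 4β-hydroxyl, and becomes a β-leaving group whenever C4 is a carbonyl; the tertiary alcohol ionises under acid. The synthesis is hard because of the crowded β face, the quaternary centre at a trans fusion, and the need to acylate the most hindered of three oxygens. The strategy rests on two readings of the skeleton: ring B with its C6 oxygen, C7 isopropyl and C10 methyl is the oxygenated p-menthane pattern of (S)-piperitone 1, and the C2–C3 pair of ring A can be excised as an alkyne, which leaves C1 and the C4 carbonyl joined in a four-membered ring (C1, C4, C5, C10) fused onto ring B.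

## Retrosynthetic reasoning

**C3–H (19 ⇒ 18).** The last bond made is the C3–H bond, so 19 is traced to ketol benzoate 18. Keeping C3 as a ketone until the end means that, when the ester is introduced, the C6 hydroxyl is the only secondary hydroxyl present. The forward reduction must deliver hydride to the β face of C3; the neighbouring 4β-hydroxyl can enforce this by intramolecular delivery from a borohydride that does not touch esters.

**C6–O acyl and silyl bonds (18 ⇒ 17 ⇒ 16).** The benzoate is exchanged for the silyl ether of 16 through diol 17. The ester is placed this late because every earlier intermediate with a C4 carbonyl would expel a C6 acyloxy group by β-elimination, whereas a silyloxy group is a far poorer leaving group.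

**C3=O and C2–Si (16 ⇒ 15 ⇒ 14 ⇒ 12).** The C3 carbonyl of 16 is taken back to a vinylsilane: 16 comes from α-silyl ketone 15, 15 from β-hydroxysilane 14, and 14 from hydroboration of vinylsilane 12. A silyl group on the β-carbon of an enone cannot simply be removed: ipso-protonation would put positive charge α to the carbonyl, and fluoride would have to expel an unstabilised vinyl anion. The silicon is therefore kept and used. It reinforces the delivery of boron to C3, and once C3 is a ketone the C2–Si bond is α to a carbonyl and cleaves under very mild conditions. One sequence thus installs the C3 oxygen and removes the silicon.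

**C4–C15 (12 ⇒ 11).** The methyl group is cut from C4, leading to trans-enone 11. The forward addition must come from the α face so that the hydroxyl is 4β. Both the C10 methyl and the 6β-silyloxy group are 1,3-diaxial to the β face of C4, so the substrate provides this bias.

**C5–H (11 ⇒ 9).** The trans fusion of 11 is derived from the cis-fused enone 9 by inversion at C5, the only stereocentre α to the ketone. This correction cannot be avoided, because the cycloaddition that builds the four-membered ring is suprafacial and gives a cis fusion. It is done by forming dienolate 10 and protonating it under kinetic control.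

**C3–C4 and C1–C2 (9 ⇒ 7 + 8).** Ring A of 9 is opened by removing C2 and C3 as trimethylsilylacetylene 8, which leaves the ring-fused cyclobutanone 7. This cut is chosen because it reduces the bicyclic problem to a monocyclic one with all ring B stereocentres in place, and because the forward step creates no stereocentre. The forward reaction has to cleave the C1–C4 bond (not C4–C5) and place silicon on C2.

**C4–C5 and C1–C10 (7 ⇒ 6 ⇒ 3 + 4, via 5).** Cyclobutanone 7 comes from dichlorocyclobutanone 6, the [2+2] adduct of silyl ether 3 with dichloroketene 5, which is generated from trichloroacetyl chloride 4. The carbonyl carbon of the ketene bonds to the less substituted alkene carbon C5, and addition anti to the two β substituents sets the quaternary C10.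

**C6–H and O–Si (3 ⇒ 2 ⇒ 1).** Silyl ether 3 is the protected form of cis-piperitol 2, which comes from (S)-piperitone 1 by carbonyl reduction. C7 is taken from the chiral pool and C6 is set by reagent control.

## Alternatives that were turned down

**Alternative 1:** Ring B is cut at C7=C8 (ring-closing metathesis) and at C5–C6 (aldol), and the C10 methyl is removed as a conjugate-addition nucleophile. In the forward key step Cu(OTf)2 with a chiral phosphoramidite catalyses the asymmetric 1,4-addition of Me3Al to 3-allylcyclohex-2-enone A1, which creates C10, and the resulting aluminium enolate is trapped at C5 by 2-isopropylacrolein A2 to give aldol adduct A3. Ring closure with the second-generation Grubbs catalyst would then give the bicyclic hydroxy ketone A4.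
- For it: three stereocentres and every ring B carbon are assembled in one step from achiral materials, the absolute configuration comes from a catalyst, the trans C5/C10 relationship can arise directly, and the route is several steps shorter than the chosen one. On step count and on independence from the chiral pool it is the stronger plan.
- Against it: the C6 configuration rests on the aldol of a hindered enolate, flanked by the new quaternary centre, with an α-branched and polymerisable enal, and the facial selectivity at C5 depends on the enolate distinguishing the allyl from the methyl group on that quaternary carbon. A3 is a β-hydroxy ketone prone to retro-aldol and dehydration. C7 must later come from hydrogenation of the trisubstituted C7=C8 bond of A4, where hydroxyl-directed delivery would add hydrogen syn to the 6β-oxygen and give the wrong C7 epimer, so the outcome depends on undirected steric control.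
- In comparison, the chosen strategy takes C7 from the pool, sets C6 by a reagent-controlled reduction before any ring is built, and lets both steer C10. Its risk sits in one bond-forming event that creates no stereocentre.

**Alternative 2:** Both rings are cut at once, at C5–C10 and C1–C2. In the forward key step Me2AlCl activates the (E)-enal of triene A5, which adds through an endo transition state to the diene at the other end of the chain and gives the trans-fused aldehyde A6.
- For it: two rings, the quaternary centre and the trans fusion form in one step with no C5 correction, and the C15 methyl and a 3-ene are in place for an epoxidation/trans-diaxial opening that matches the 3α,4β-diol. On ring-fusion control and on the diol logic it is stronger than the chosen plan.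
- Against it: the formyl carbon on C1 of A6 is not part of the target and must be removed by decarbonylation. The acyclic triene A5 needs an anti-aldol for C6/C7 and two trisubstituted alkenes of defined geometry, so the linear sequence before the key step is long. The dienophile is β,β-disubstituted and the diene terminus carries a branched allylic centre, which both lower reactivity. The later epoxide opening must take place on the crowded β face of C4.
- In comparison, the chosen route reaches the bicyclic core in five steps from 1 with no sacrificial carbon, and pays for this with the C5 inversion.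

**Alternative 3:** Ring B is cut at C6–C7. In the forward key step ZnBr2 promotes the carbonyl-ene cyclisation of aldehyde A7 onto the trisubstituted alkene of its side chain and gives dienol A8, with a new C6–C7 bond and an isopropenyl group on C7.
- For it: this cyclisation type is robust, its chair transition state sets C6 and C7 relative to C5 in one step, and the 3-ene is again ready for diol formation. In reliability of the key step it is clearly stronger than the chosen plan.
- Against it: the chair places the hydroxyl of A8 equatorial, which is 6α and opposite to the target, so an inversion at a very hindered carbinol (oxidation/reduction or displacement) is needed. The isopropenyl group must be hydrogenated in the presence of the ring alkene. The quaternary C10 with its trans C5 neighbour is moved into A7, whose enantioselective preparation is itself a substantial task.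
- In comparison, the chosen strategy gets C6 right without inversion and draws absolute configuration from the pool, and accepts an unprecedented key step in exchange.

Key step: step 5

Assumption: (S)-(+)-piperitone 1 is purchased in high enantiomeric purity and, since its stereocentre is α to the ketone, is used without prior exposure to base.

## Route

**Step 1**
Reactants: 1 (S)-piperitone
Product: 2 cis-piperitol, (1R,6S)-3-methyl-6-(propan-2-yl)cyclohex-2-en-1-ol
Conditions: LiBH(s-Bu)3, THF, −78 °C; then NaOH, H2O2, 0 °C
Reagents that add atoms: none
Why: 1,2-reduction of a β-substituted cyclohexenone by a bulky trialkylborohydride (the β-methyl group suppresses conjugate reduction); hydride arrives along the equatorial trajectory of the half-chair with the isopropyl group pseudo-equatorial, so the new C6 hydroxyl is pseudo-axial and cis to the isopropyl group (6β).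

**Step 2**
Reactants: 2 cis-piperitol
Product: 3 tert-butyldimethylsilyl ether of cis-piperitol, tert-butyl(dimethyl){[(1R,6S)-3-methyl-6-(propan-2-yl)cyclohex-2-en-1-yl]oxy}silane
Conditions: TBSOTf, 2,6-lutidine, CH2Cl2, −78 → 0 °C
Reagents that add atoms: tert-butyldimethylsilyl trifluoromethanesulfonate, CC(C)(C)[Si](C)(C)OS(=O)(=O)C(F)(F)F
Why: Silyl triflate silylation of a hindered secondary allylic alcohol; the bulky ether oxygen is too weakly nucleophilic to intercept the ketene and later shields the β face.

**Step 3**
Reactants: 3 silyl ether of cis-piperitol; 4 trichloroacetyl chloride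
Product: 6 cis-fused 8,8-dichloro-5-(tert-butyldimethylsilyloxy)-1-methyl-4-(propan-2-yl)bicyclo[4.2.0]octan-7-one (C4 carbonyl on C5 and CCl2 on C10; both new bonds α), via dichloroketene 5 (not isolated)
Conditions: Zn–Cu couple, POCl3, Et2O, rt, slow addition of 4
Reagents that add atoms: none
Why: Thermal ketene–alkene [2+2] cycloaddition; the electrophilic central ketene carbon bonds to the less substituted C5 and the CCl2 carbon to C10, where positive charge is better supported. Approach anti to the pseudo-axial 6β-silyloxy and the 7β-isopropyl groups sets C10 (methyl β) and the cis-related C5 from the α face.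

**Step 4**
Reactants: 6 dichlorocyclobutanone
Product: 7 cis-fused 5-(tert-butyldimethylsilyloxy)-1-methyl-4-(propan-2-yl)bicyclo[4.2.0]octan-7-one (5β-H, 6β-OTBS, 7β-isopropyl, 10β-methyl)
Conditions: Zn, NH4Cl, MeOH, rt
Reagents that add atoms: none
Why: Reductive dechlorination of an α,α-dichloroketone through its zinc enolate; no stereocentre is touched and the silyl ether survives the near-neutral medium.

**Step 5**
Reactants: 7 ring-fused cyclobutanone; 8 trimethylsilylacetylene
Product: 9 6β-(tert-butyldimethylsilyloxy)-2-(trimethylsilyl)-15-nor-5β-eudesm-2-en-4-one (cis-fused)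
Conditions: Ni(cod)2 (10–20 mol%), PCy3 (20–40 mol%), toluene, 100 °C, sealed tube, 8 (3 equiv) added slowly
Reagents that add atoms: none
Why: Proposed new method: zerovalent nickel should couple the C4 carbonyl of 7 and the alkyne oxidatively to an oxanickelacyclopentene in which the unsubstituted alkyne carbon (future C3) is bonded to C4 and the silyl-bearing carbon (future C2) to nickel; β-carbon elimination, driven by release of ring strain, then breaks C1–C4 to give a seven-membered nickelacycle (Ni, C2, C3, C4, C5, C10, C1), and C(sp3)–C(sp2) reductive elimination forms C1–C2 and frees the catalyst. The closest known reaction type is the nickel-catalysed intermolecular [4+2] insertion of internal alkynes into 3-substituted cyclobutanones, and of alkynes into 2-substituted azetidin-3-ones; a ring-fused 2,3-disubstituted cyclobutanone and a terminal silylalkyne have not been used. Ring A closes in the reductive elimination from the seven-membered nickelacycle, that is, as a two-carbon ring expansion of the four-membered ring. No stereocentre is formed; C5 and C10 are spectators, so the cis fusion of 7 is carried into 9. Cleavage of C1–C4 is expected because migration of the methylene carbon gives a primary nickel alkyl with no β-hydrogen (C10 is quaternary), whereas cleavage of C4–C5 would put nickel on a secondary carbon next to the silyloxy group. The alkyne orientation is expected from the preference of silicon for the nickel-bound carbon and from sterics, since only the CH terminus can reach the hindered carbonyl carbon. Oligomerisation of the terminal alkyne is the competing pathway and is held back by the bulky phosphine and slow addition of 8.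

**Step 6**
Reactants: 9 cis-fused enone
Product: 11 6β-(tert-butyldimethylsilyloxy)-2-(trimethylsilyl)-15-nor-5α-eudesm-2-en-4-one (trans-fused), via lithium dienolate 10 (not isolated)
Conditions: LiN(i-Pr)2, THF, −78 °C; then AcOH, −78 °C
Reagents that add atoms: none
Why: Kinetic α′-deprotonation of an enone followed by irreversible C-protonation of the cross-conjugated dienolate; the β face of C5 lies between the pseudo-axial C10 methyl and the 6β-silyloxy group (held axial by allylic strain with the enolate oxygen), so the proton should enter from the α face and give the trans fusion (5S). The low temperature keeps the β-silyloxy group from being eliminated.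

**Step 7**
Reactants: 11 trans-fused enone
Product: 12 6β-(tert-butyldimethylsilyloxy)-2-(trimethylsilyl)-5α-eudesm-2-en-4β-ol (4α-methyl)
Conditions: MeLi, CeCl3, THF, −78 °C; then aq. NH4Cl
Reagents that add atoms: methyllithium, [Li]C
Why: Organocerium 1,2-addition to a hindered, enolisable enone (low basicity, no conjugate addition); the C10 methyl and the 6β-silyloxy group are both 1,3-diaxial to the β face of C4, so the methyl group should add from the α face and set C4 (hydroxyl β).

**Step 8**
Reactants: 12 tertiary allylic alcohol
Product: 14 6β-(tert-butyldimethylsilyloxy)-2β-(trimethylsilyl)-5α-eudesmane-3α,4β-diol, via C3 organoborane 13 (not isolated)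
Conditions: BH3·THF, THF, 0 °C → rt; then NaOH, H2O2, 0 °C
Reagents that add atoms: hydrogen peroxide, OO
Why: Hydroboration–oxidation of a vinylsilane; boron goes to C3, the only CH terminus, which is β to silicon and proximal to the allylic oxygen, and syn addition from the α face, anti to the 4β-oxygen and the C10 methyl, is expected (3α-OH, 2β-Si). The configuration at C2 and C3 is of no consequence, because C3 is oxidised in step 9 and C2 becomes CH2. Diol 14 is taken on without exposure to acid, since its anti-periplanar hydroxyl and silyl groups invite Peterson elimination.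

**Step 9**
Reactants: 14 β-hydroxysilane
Product: 16 6β-(tert-butyldimethylsilyloxy)-4β-hydroxy-5α-eudesman-3-one, via α-silyl ketone 15 (not isolated)
Conditions: Dess–Martin periodinane, pyridine, CH2Cl2, 0 °C → rt; then K2CO3 (cat.), MeOH, 0 °C
Reagents that add atoms: none
Why: Buffered periodinane oxidation of the secondary alcohol avoids the acid-triggered Peterson elimination of the β-hydroxysilane, and the trans-diaxial diol cannot form the cyclic iodine ester needed for glycol cleavage. The resulting α-silyl ketone is protodesilylated through its enolate by catalytic base in methanol, leaving C2 as CH2.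

**Step 10**
Reactants: 16 silyl ether ketol
Product: 17 4β,6β-dihydroxy-5α-eudesman-3-one
Conditions: HF·pyridine, THF, 0 °C → rt
Reagents that add atoms: none
Why: Fluoride cleavage of a hindered secondary silyl ether under mildly acidic conditions, which avoids a base-induced acyloin shift of the tertiary α-ketol.

**Step 11**
Reactants: 17 diol ketone
Product: 18 6β-benzoyloxy-4β-hydroxy-5α-eudesman-3-one
Conditions: BzCl, pyridine, DMAP (cat.), CH2Cl2, rt → 40 °C
Reagents that add atoms: benzoyl chloride, O=C(Cl)c1ccccc1
Why: DMAP-catalysed acylation; the C6 hydroxyl is the only secondary one present (C3 is a ketone, the 4β-hydroxyl is tertiary), so the benzoate should go to C6 alone.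

**Step 12**
Reactants: 18 ketol benzoate
Product: 19 6β-benzoyloxy-5α-eudesmane-3α,4β-diol, (3R,4R,5S,6R,7S,10S), the target CNP0187831.1
Conditions: Me4NBH(OAc)3, MeCN/AcOH, −30 → 0 °C
Reagents that add atoms: none
Why: Hydroxyl-directed triacetoxyborohydride reduction (Evans–Saksena type), here across a 1,2-ketol; the axial 4β-hydroxyl exchanges onto boron and delivers hydride intramolecularly to the β face of C3, giving the 3α-alcohol trans to it. Triacetoxyborohydride does not reduce the benzoate.

## Compound list

1 | (S)-piperitone, (6S)-3-methyl-6-(propan-2-yl)cyclohex-2-en-1-one | CC1=CC(=O)[C@H](C(C)C)CC1 | starting material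
2 | cis-piperitol, (1R,6S)-3-methyl-6-(propan-2-yl)cyclohex-2-en-1-ol | CC(C)[C@@H]1CCC(C)=C[C@@H]1O | intermediate
3 | tert-butyldimethylsilyl ether of cis-piperitol | CC(C)[C@@H]1CCC(C)=C[C@@H]1O[Si](C)(C)C(C)(C)C | intermediate
4 | trichloroacetyl chloride | ClC(Cl)(Cl)C(Cl)=O | starting material
5 | dichloroketene | ClC(Cl)=C=O | intermediate
6 | cis-fused 8,8-dichloro-5-(tert-butyldimethylsilyloxy)-1-methyl-4-(propan-2-yl)bicyclo[4.2.0]octan-7-one (5β-H, 6β-OTBS, 7β-isopropyl, 10β-methyl) | CC(C)[C@@H]1CC[C@@]2(C)C(Cl)(Cl)C(=O)[C@H]2[C@@H]1O[Si](C)(C)C(C)(C)C | intermediate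
7 | cis-fused 5-(tert-butyldimethylsilyloxy)-1-methyl-4-(propan-2-yl)bicyclo[4.2.0]octan-7-one (5β-H, 6β-OTBS, 7β-isopropyl, 10β-methyl) | CC(C)[C@@H]1CC[C@@]2(C)CC(=O)[C@H]2[C@@H]1O[Si](C)(C)C(C)(C)C | intermediate
8 | trimethylsilylacetylene | C#C[Si](C)(C)C | starting material
9 | 6β-(tert-butyldimethylsilyloxy)-2-(trimethylsilyl)-15-nor-5β-eudesm-2-en-4-one (cis-fused) | CC(C)[C@@H]1CC[C@@]2(C)CC([Si](C)(C)C)=CC(=O)[C@H]2[C@@H]1O[Si](C)(C)C(C)(C)C | intermediate
10 | lithium 6β-(tert-butyldimethylsilyloxy)-2-(trimethylsilyl)-15-nor-eudesma-2,4-dien-4-olate | CC(C)[C@@H]1CC[C@@]2(C)CC([Si](C)(C)C)=CC(O[Li])=C2[C@@H]1O[Si](C)(C)C(C)(C)C | intermediate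
11 | 6β-(tert-butyldimethylsilyloxy)-2-(trimethylsilyl)-15-nor-5α-eudesm-2-en-4-one (trans-fused) | CC(C)[C@@H]1CC[C@@]2(C)CC([Si](C)(C)C)=CC(=O)[C@@H]2[C@@H]1O[Si](C)(C)C(C)(C)C | intermediate
12 | 6β-(tert-butyldimethylsilyloxy)-2-(trimethylsilyl)-5α-eudesm-2-en-4β-ol | CC(C)[C@@H]1CC[C@@]2(C)CC([Si](C)(C)C)=C[C@](C)(O)[C@@H]2[C@@H]1O[Si](C)(C)C(C)(C)C | intermediate
13 | 3α-boryl-4β-boryloxy-6β-(tert-butyldimethylsilyloxy)-2β-(trimethylsilyl)-5α-eudesmane (drawn as the bis-BH2 species) | CC(C)[C@@H]1CC[C@@]2(C)C[C@H]([Si](C)(C)C)[C@@H](B)[C@](C)(OB)[C@@H]2[C@@H]1O[Si](C)(C)C(C)(C)C | intermediate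
14 | 6β-(tert-butyldimethylsilyloxy)-2β-(trimethylsilyl)-5α-eudesmane-3α,4β-diol | CC(C)[C@@H]1CC[C@@]2(C)C[C@H]([Si](C)(C)C)[C@@H](O)[C@](C)(O)[C@@H]2[C@@H]1O[Si](C)(C)C(C)(C)C | intermediate
15 | 6β-(tert-butyldimethylsilyloxy)-4β-hydroxy-2β-(trimethylsilyl)-5α-eudesman-3-one | CC(C)[C@@H]1CC[C@@]2(C)C[C@H]([Si](C)(C)C)C(=O)[C@](C)(O)[C@@H]2[C@@H]1O[Si](C)(C)C(C)(C)C | intermediate
16 | 6β-(tert-butyldimethylsilyloxy)-4β-hydroxy-5α-eudesman-3-one | CC(C)[C@@H]1CC[C@@]2(C)CCC(=O)[C@](C)(O)[C@@H]2[C@@H]1O[Si](C)(C)C(C)(C)C | intermediate
17 | 4β,6β-dihydroxy-5α-eudesman-3-one | CC(C)[C@@H]1CC[C@@]2(C)CCC(=O)[C@](C)(O)[C@@H]2[C@@H]1O | intermediate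
18 | 6β-benzoyloxy-4β-hydroxy-5α-eudesman-3-one | CC(C)[C@@H]1CC[C@@]2(C)CCC(=O)[C@](C)(O)[C@@H]2[C@@H]1OC(=O)c1ccccc1 | intermediate
19 | 6β-benzoyloxy-5α-eudesmane-3α,4β-diol, (3R,4R,5S,6R,7S,10S) | CC(C)[C@@H]1CC[C@@]2(C)CC[C@@H](O)[C@](C)(O)[C@@H]2[C@@H]1OC(=O)c1ccccc1 | target

Total step count: 12. Longest linear sequence: 12 steps (from 1).

## Least certain steps

**Step 5 (key step).** What may go wrong: oligomerisation or cyclotrimerisation of the terminal alkyne on zerovalent nickel may outrun oxidative cyclisation with a carbonyl that has a tertiary α-carbon; β-carbon elimination may take the C4–C5 bond, after which nickel sits next to the silyloxy group and is lost through β-elimination; or the alkyne may insert with reversed orientation. None of these selectivities has been tested on a ring-fused cyclobutanone with a terminal silylalkyne. Fallback with known chemistry, from 7, returning at 16: the same C1–C4 bond is cut oxidatively and ring A is closed by aldol condensation. Cyclobutanone 7 is enolised towards the C1 methylene and silylated (LiN(i-Pr)2, Me3SiCl) to give cyclobutenyl silyl ether F1. Ozonolysis (O3; then Me2S) gives formyl acid F2, with the C1 aldehyde on C10 and the C4 acid on C5. Wittig methoxymethylenation of the non-enolisable aldehyde (excess Ph3P=CHOMe) gives enol ether acid F3, and MeLi converts its carboxylate into methyl ketone F4, whose methyl group is the future C3. Aqueous acid unmasks keto-aldehyde F5, and pyrrolidine/AcOH closes the C2=C3 bond by intramolecular aldol condensation; the acetyl-bearing C5 should equilibrate to its equatorial epimer before closure, giving the silicon-free trans-enone F6 (a cis-fused product would be corrected as in step 6). Methyl addition as in step 7 gives allylic alcohol F7, hydroboration–oxidation with boron directed to C3 anti to the allylic oxygen gives diol F8, and oxidation of its secondary hydroxyl as in step 9 gives 16. The cost is about five extra steps and a hydroboration without the support of silicon.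

**Step 6.** What may go wrong: deprotonation at the hindered tertiary C5 may be incomplete or diverted to the γ-methylene C1; protonation on oxygen followed by unselective ketonisation may erode the facial preference; and loss of the β-silyloxy group by elimination becomes possible if the dienolate warms. Fallback from 9, returning at 11: kinetic control is given up for thermodynamic control. Compound 9 is equilibrated with 11 by a mild amidine base (1,8-diazabicyclo[5.4.0]undec-7-ene, toluene, rt), without a metal enolate; 11 is separated and recovered 9 is recycled. No new compound is involved.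

**Step 8.** What may go wrong: hydroboration may be slow at an alkene that carries a trimethylsilyl group and adjoins a quaternary carbinol, boron may leak to C2, and the C3 borane, which is anti-periplanar to the 4β-boryloxy group, may be lost by β-elimination before it is oxidised. Fallback from 12, returning at 15 (and thus 16): the oxygen is brought in by epoxidation instead. Hydroxyl-directed epoxidation (VO(acac)2, t-BuOOH) gives epoxysilane F9. LiAlH4 opens it at the silicon-bearing C2, the usual regiochemistry of α,β-epoxysilanes, to give β-hydroxysilane F10. Its oxidation under the conditions of step 9 gives 15, since the C3 configuration is erased.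

**Step 11.** What may go wrong: acylation of the 6β-hydroxyl, which is axial, flanked by the isopropyl group and syn-axial to both the C10 methyl and the 4β-hydroxyl, may be so slow that forcing conditions degrade the α-ketol or acylate O4. Fallback from 17, returning at 18: the syn-diaxial 1,3-diol is used instead of direct acylation. Trimethyl orthobenzoate with catalytic camphorsulfonic acid bridges O4 and O6 as cyclic orthoester F11. Mild aqueous acetic acid then opens it to the hydroxy benzoate; acyl transfer between the two syn-axial oxygens should settle the ester on the secondary C6 oxygen, giving 18.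

## Further compounds

F1 | step 5 | trimethylsilyl enol ether of 7 (cyclobutene, C1=C4–OSiMe3) | CC(C)[C@@H]1CC[C@@]2(C)C=C(O[Si](C)(C)C)[C@H]2[C@@H]1O[Si](C)(C)C(C)(C)C
F2 | step 5 | formyl acid: 2-(tert-butyldimethylsilyloxy)-6-formyl-6-methyl-3-(propan-2-yl)cyclohexane-1-carboxylic acid (CHO and CO2H cis) | CC(C)[C@@H]1CC[C@@](C)(C=O)[C@@H](C(=O)O)[C@@H]1O[Si](C)(C)C(C)(C)C
F3 | step 5 | 2-(tert-butyldimethylsilyloxy)-6-(2-methoxyethenyl)-6-methyl-3-(propan-2-yl)cyclohexane-1-carboxylic acid (E/Z mixture) | CC(C)[C@@H]1CC[C@@](C)(C=COC)[C@@H](C(=O)O)[C@@H]1O[Si](C)(C)C(C)(C)C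
F4 | step 5 | 1-[2-(tert-butyldimethylsilyloxy)-6-(2-methoxyethenyl)-6-methyl-3-(propan-2-yl)cyclohexyl]ethan-1-one (E/Z mixture) | CC(C)[C@@H]1CC[C@@](C)(C=COC)[C@@H](C(C)=O)[C@@H]1O[Si](C)(C)C(C)(C)C
F5 | step 5 | 2-[2-acetyl-3-(tert-butyldimethylsilyloxy)-1-methyl-4-(propan-2-yl)cyclohexyl]acetaldehyde | CC(C)[C@@H]1CC[C@@](C)(CC=O)[C@@H](C(C)=O)[C@@H]1O[Si](C)(C)C(C)(C)C
F6 | step 5 | 6β-(tert-butyldimethylsilyloxy)-15-nor-5α-eudesm-2-en-4-one | CC(C)[C@@H]1CC[C@@]2(C)CC=CC(=O)[C@@H]2[C@@H]1O[Si](C)(C)C(C)(C)C
F7 | step 5 | 6β-(tert-butyldimethylsilyloxy)-5α-eudesm-2-en-4β-ol | CC(C)[C@@H]1CC[C@@]2(C)CC=C[C@](C)(O)[C@@H]2[C@@H]1O[Si](C)(C)C(C)(C)C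
F8 | step 5 | 6β-(tert-butyldimethylsilyloxy)-5α-eudesmane-3α,4β-diol | CC(C)[C@@H]1CC[C@@]2(C)CC[C@@H](O)[C@](C)(O)[C@@H]2[C@@H]1O[Si](C)(C)C(C)(C)C
F0 | step 6 | none | none
F9 | step 8 | 2β,3β-epoxy-6β-(tert-butyldimethylsilyloxy)-2α-(trimethylsilyl)-5α-eudesman-4β-ol | CC(C)[C@@H]1CC[C@@]2(C)C[C@]3([Si](C)(C)C)O[C@@H]3[C@](C)(O)[C@@H]2[C@@H]1O[Si](C)(C)C(C)(C)C
F10 | step 8 | 6β-(tert-butyldimethylsilyloxy)-2β-(trimethylsilyl)-5α-eudesmane-3β,4β-diol | CC(C)[C@@H]1CC[C@@]2(C)C[C@H]([Si](C)(C)C)[C@H](O)[C@](C)(O)[C@@H]2[C@@H]1O[Si](C)(C)C(C)(C)C
F11 | step 11 | cyclic 4β,6β-orthobenzoate of 17 (2-methoxy-2-phenyl-1,3-dioxane, mixture at the orthoester carbon) | CC(C)[C@@H]1CC[C@@]2(C)CCC(=O)[C@](C)(OC3(OC)c4ccccc4)[C@@H]2[C@@H]1O3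
A1 | alternative 1 | 3-allylcyclohex-2-en-1-one | C=CCC1=CC(=O)CCC1
A2 | alternative 1 | 2-isopropylacrolein (3-methyl-2-methylidenebutanal) | CC(C)C(=C)C=O
A3 | alternative 1 | aldol adduct, 3-allyl-2-(1-hydroxy-3-methyl-2-methylidenebutyl)-3-methylcyclohexan-1-one with C5, C6 and C10 as in 19 | C=CC[C@@]1(C)CCCC(=O)[C@@H]1[C@H](O)C(=C)C(C)C
A4 | alternative 1 | metathesis product, 6β-hydroxy-15-nor-5α-eudesm-7-en-4-one | CC(C)C1=CC[C@@]2(C)CCCC(=O)[C@@H]2[C@@H]1O
A5 | alternative 2 | (2E,8E)-7-(tert-butyldimethylsilyloxy)-3,9-dimethyl-6-(propan-2-yl)undeca-2,8,10-trienal (C6/C7 anti) | O=C/C=C(\C)CC[C@@H](C(C)C)[C@@H](O[Si](C)(C)C(C)(C)C)/C=C(\C)C=C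
A6 | alternative 2 | 6β-(tert-butyldimethylsilyloxy)-5α-eudesm-3-ene-1β-carbaldehyde | CC(C)[C@@H]1CC[C@@]2(C)[C@H](C=O)CC=C(C)[C@@H]2[C@@H]1O[Si](C)(C)C(C)(C)C
A7 | alternative 3 | 2,6-dimethyl-6-(4-methylpent-3-en-1-yl)cyclohex-2-ene-1-carbaldehyde (formyl cis to the C6 methyl) | CC(C)=CCC[C@@]1(C)CCC=C(C)[C@@H]1C=O
A8 | alternative 3 | 5α-eudesma-3,11-dien-6α-ol | CC(=C)[C@@H]1CC[C@@]2(C)CCC=C(C)[C@@H]2[C@H]1O
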